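**Assumption (one line):** the SMILES is read literally, i.e. (3Z,6S,7S,3'R,3a'S,7a'S) with H‑6/H‑7 trans (C5 exo, C7a endo on the 2‑oxabicyclo[2.2.1]heptan‑3‑one). Locants: unit A = C1(=O)–O2–C3(=C8–C11)–C3a=C7a with ring carbons C4–C7; unit B primed, C8' = butanoyl C=O; inter‑unit bonds C6–C3' and C7–C7a'.

## Retrosynthetic overview

1. Target ⇐ (Z)‑butylidene butenolide by Sonogashira coupling/5‑exo lactonisation on a ring‑A enol triflate; the C8' ketone comes from the carbinol carbon of the starting amino acid.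
2. Ring A ⇐ Dieckmann closure; five‑membered carbocycle (bond C7–C7a') ⇐ intramolecular Michael addition of the γ‑lactone enolate to an (E)‑enoate on C6 (one pot; sets C7a' and C7, H‑6/H‑7 trans).
3. γ‑Lactone with C3' and C6 ⇐ hydroxyl‑directed (Z)‑allylboration of an α‑hydroxy ketone (bond C3'–C6), then lactonisation and cross‑metathesis.
4. Ring B with C3a' ⇐ Diels–Alder reaction (key step) of an (S)‑α'‑hydroxy vinyl ketone from L‑norvaline with methyl pentadienoate; this one purchased stereocentre relays to all others.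
5. Ring order: B (cycloaddition) → γ‑lactone → five‑membered carbocycle → A → butenolide.

## Route

Step 1
Reactants: 1 L‑norvaline [(2S)‑2‑aminopentanoic acid]
Product: 2 (2S)‑2‑hydroxypentanoic acid
Conditions: NaNO2, 1 M H2SO4, H2O, 0 °C → rt
Reagents that add atoms: water, O
Why: Diazotisation/hydrolysis of an α‑amino acid proceeds with net retention (double inversion through the α‑lactone), giving the (S)‑hydroxy acid.

Step 2
Reactants: 2 (2S)‑2‑hydroxypentanoic acid
Product: 3 (2S)‑2‑hydroxy‑N‑methoxy‑N‑methylpentanamide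
Conditions: MeNH(OMe), DCC, HOBt (cat.), CH2Cl2, 0 °C → rt
Reagents that add atoms: N,O‑dimethylhydroxylamine, CNOC
Why: Carbodiimide amide coupling gives the Weinreb amide without touching the stereocentre.

Step 3
Reactants: 3 (2S)‑2‑hydroxy‑N‑methoxy‑N‑methylpentanamide
Product: 4 (4S)‑4‑hydroxyhept‑1‑en‑3‑one
Conditions: CH2=CHMgBr (2.5 equiv), THF, −78 → 0 °C; then 1 M HCl, 0 °C
Reagents that add atoms: vinylmagnesium bromide, C=C[Mg]Br
Why: Weinreb ketone synthesis stops at the chelated tetrahedral intermediate, and the acidic quench keeps the released amine protonated so it cannot add to the vinyl ketone.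

Step 4
Reactants: 4 (4S)‑4‑hydroxyhept‑1‑en‑3‑one; 5 methyl (2E)‑penta‑2,4‑dienoate
Product: 6 methyl (1R,6S)‑6‑[(2S)‑2‑hydroxypentanoyl]cyclohex‑2‑ene‑1‑carboxylate (cis)
Conditions: 5 (3 equiv), BHT (cat.), toluene, 80 °C, sealed tube
Reagents that add atoms: none
Why: Key intermolecular Diels–Alder reaction (ortho, endo) builds ring B; the s‑cis enone, held planar by its O–H···O=C hydrogen bond, is attacked on the face opposite the propyl group, which sets C3a' as S (C7a' stays epimerisable and is fixed later).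

Step 5
Reactants: 7 methyl (2E,4E)‑hexa‑2,4‑dienoate (methyl sorbate)
Product: 8 methyl (3E)‑hexa‑3,5‑dienoate
Conditions: LiN(i‑Pr)2, THF–DMPU, −78 °C; then AcOH, −78 °C
Reagents that add atoms: none
Why: Deconjugative isomerisation: kinetic α‑protonation of the extended lithium enolate gives the 3,5‑dienoate.

Step 6
Reactants: 8 methyl (3E)‑hexa‑3,5‑dienoate
Product: 9 methyl (4Z)‑6‑(4,4,5,5‑tetramethyl‑1,3,2‑dioxaborolan‑2‑yl)hex‑4‑enoate
Conditions: pinacolborane, Ni(cod)2 (2.5 mol %), PCy3 (2.5 mol %), toluene, rt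
Reagents that add atoms: pinacolborane, B1OC(C)(C)C(C)(C)O1
Why: Nickel‑catalysed 1,4‑hydroboration of a terminal 1,3‑diene through an s‑cis π‑allyl intermediate gives the (Z)‑allylboronate.

Step 7
Reactants: 6 methyl (1R,6S)‑6‑[(2S)‑2‑hydroxypentanoyl]cyclohex‑2‑ene‑1‑carboxylate; 9 methyl (4Z)‑6‑(pinacolatoboryl)hex‑4‑enoate
Product: 10 methyl (1R,6S)‑6‑{(1R,2S)‑2‑ethenyl‑1‑hydroxy‑1‑[(1S)‑1‑hydroxybutyl]‑5‑methoxy‑5‑oxopentyl}cyclohex‑2‑ene‑1‑carboxylate (3'R; 6S; 8'S)
Conditions: 9 (1.3 equiv), 4 Å MS, toluene, rt → 40 °C; then aq. NaHCO3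
Reagents that add atoms: none
Why: Hydroxyl‑directed allylboration: boron binds the C8' hydroxyl and delivers the allyl group through a chair transition state fused to the five‑membered chelate, on the face anti to propyl (C3' R), while the (Z)‑geometry puts the ester chain axial and gives C6 S.

Step 8
Reactants: 10 diol diester
Product: 11 8'‑O‑triethylsilyl ether of 10 [1‑[(1S)‑1‑(triethylsilyloxy)butyl] in place of 1‑[(1S)‑1‑hydroxybutyl]]
Conditions: Et3SiCl, imidazole, DMF, 0 °C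
Reagents that add atoms: chlorotriethylsilane, CC[Si](Cl)(CC)CC
Why: Silyl ether formation selects the secondary hydroxyl over the hindered tertiary one.

Step 9
Reactants: 11 silyl ether hydroxy diester
Product: 12 methyl (4S)‑4‑{(1R,3aR,7aS)‑3‑oxo‑1‑[(1S)‑1‑(triethylsilyloxy)butyl]‑1,3,3a,6,7,7a‑hexahydro‑2‑benzofuran‑1‑yl}hex‑5‑enoate (cis‑fused γ‑lactone; 3'R,3a'S,7a'R,6S,8'S)
Conditions: CSA (10 mol %), toluene, 50 °C
Reagents that add atoms: none
Why: Acid‑catalysed lactonisation of the tertiary carbinol onto the cis ring ester closes the five‑membered lactone in preference to the six‑membered alternative with the chain ester.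

Step 10
Reactants: 12 γ‑lactone vinyl ester; 13 tert‑butyl acrylate
Product: 14 1‑tert‑butyl 7‑methyl (2E,4S)‑4‑{(1R,3aR,7aS)‑3‑oxo‑1‑[(1S)‑1‑(triethylsilyloxy)butyl]‑1,3,3a,6,7,7a‑hexahydro‑2‑benzofuran‑1‑yl}hept‑2‑enedioate
Conditions: 13 (5 equiv), second‑generation Hoveyda–Grubbs catalyst (5 mol %), CH2Cl2, 40 °C
Reagents that add atoms: none
Why: Olefin cross‑metathesis of the terminal vinyl group with the acrylate gives the (E)‑enoate; the cyclic disubstituted alkene of ring B is a poor metathesis partner.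

Step 11
Reactants: 14 (E)‑enoate γ‑lactone
Product: 16 ring‑A β‑keto ester in its enol form (C3a–OH; C7a–CO2t‑Bu; 8'‑OSiEt3; 6S,7S,3'R,3a'S,7a'S,8'S), via Michael adduct diester 15 (not isolated)
Conditions: KN(SiMe3)2 (2.2 equiv), THF, −78 °C → rt; then AcOH
Reagents that add atoms: none
Why: Intramolecular Michael addition (5‑exo‑trig) of the lactone dienolate through C7a', on the face of the C6 tether and with the allylic C6–H eclipsing the enoate, sets C7a' and places the C5 and C7a chains trans; the ester enolate so formed then closes ring A by Dieckmann condensation.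

Step 12
Reactants: 16 β‑keto ester (enol)
Product: 17 enol triflate of 16 (C3a–OSO2CF3; C3a=C7a)
Conditions: PhNTf2, i‑Pr2NEt, DMAP (cat.), CH2Cl2, rt
Reagents that add atoms: N‑phenylbis(trifluoromethanesulfonimide), O=S(=O)(N(c1ccccc1)S(=O)(=O)C(F)(F)F)C(F)(F)F
Why: O‑Triflation of the β‑keto ester enol gives the endocyclic tetrasubstituted vinyl triflate.

Step 13
Reactants: 17 enol triflate tert‑butyl ester silyl ether
Product: 18 hydroxy acid triflate (C7a–CO2H; C3a–OTf; free 8'‑OH)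
Conditions: CF3CO2H–CH2Cl2 (1:4), H2O (2 equiv), 0 °C → rt
Reagents that add atoms: none
Why: Acidolysis removes the tert‑butyl ester (loss of isobutene) and the triethylsilyl ether, while the vinyl triflate and the lactone survive.

Step 14
Reactants: 18 hydroxy acid triflate
Product: 19 keto acid triflate (8'‑ketone = butanoyl on C3')
Conditions: Dess–Martin periodinane, CH2Cl2, rt
Reagents that add atoms: none
Why: Dess–Martin oxidation turns the C8' carbinol into the ketone under non‑basic conditions, before acyl migration from the neighbouring lactone can occur.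

Step 15
Reactants: 19 keto acid triflate; 20 pent‑1‑yne
Product: 22 target (3Z,6S,7S,3'R,3a'S,7a'S), via enyne keto acid 21 (not isolated)
Conditions: 20 (1.5 equiv), PdCl2(PPh3)2 (5 mol %), CuI (10 mol %), Et3N, MeCN, rt → 50 °C
Reagents that add atoms: none
Why: Sonogashira coupling of the vinyl triflate is followed in the same pot by 5‑exo‑dig anti addition of the carboxylate to the alkyne, giving the (Z)‑butylidene butenolide.

## Compound list

1 | L‑norvaline | CCC[C@H](N)C(=O)O | starting material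
2 | (2S)‑2‑hydroxypentanoic acid | CCC[C@H](O)C(=O)O | intermediate
3 | (2S)‑2‑hydroxy‑N‑methoxy‑N‑methylpentanamide | CCC[C@H](O)C(=O)N(C)OC | intermediate
4 | (4S)‑4‑hydroxyhept‑1‑en‑3‑one | CCC[C@H](O)C(=O)C=C | intermediate
5 | methyl (2E)‑penta‑2,4‑dienoate | C=C/C=C/C(=O)OC | starting material
6 | methyl (1R,6S)‑6‑[(2S)‑2‑hydroxypentanoyl]cyclohex‑2‑ene‑1‑carboxylate | CCC[C@H](O)C(=O)[C@H]1CCC=C[C@H]1C(=O)OC | intermediate
7 | methyl (2E,4E)‑hexa‑2,4‑dienoate | C/C=C/C=C/C(=O)OC | starting material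
8 | methyl (3E)‑hexa‑3,5‑dienoate | C=C/C=C/CC(=O)OC | intermediate
9 | methyl (4Z)‑6‑(4,4,5,5‑tetramethyl‑1,3,2‑dioxaborolan‑2‑yl)hex‑4‑enoate | COC(=O)CC/C=C\CB1OC(C)(C)C(C)(C)O1 | intermediate
10 | diol diester, methyl (1R,6S)‑6‑{(1R,2S)‑2‑ethenyl‑1‑hydroxy‑1‑[(1S)‑1‑hydroxybutyl]‑5‑methoxy‑5‑oxopentyl}cyclohex‑2‑ene‑1‑carboxylate | COC(=O)CC[C@@H](C=C)[C@](O)([C@@H](O)CCC)[C@H]1CCC=C[C@H]1C(=O)OC | intermediate
11 | 8'‑O‑triethylsilyl ether of 10 | COC(=O)CC[C@@H](C=C)[C@](O)([C@@H](O[Si](CC)(CC)CC)CCC)[C@H]1CCC=C[C@H]1C(=O)OC | intermediate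
12 | cis‑fused γ‑lactone, methyl (4S)‑4‑{(1R,3aR,7aS)‑3‑oxo‑1‑[(1S)‑1‑(triethylsilyloxy)butyl]‑1,3,3a,6,7,7a‑hexahydro‑2‑benzofuran‑1‑yl}hex‑5‑enoate | COC(=O)CC[C@@H](C=C)[C@@]1([C@@H](O[Si](CC)(CC)CC)CCC)OC(=O)[C@@H]2C=CCC[C@H]12 | intermediate
13 | tert‑butyl acrylate | C=CC(=O)OC(C)(C)C | starting material
14 | (E)‑enoate, 1‑tert‑butyl 7‑methyl (2E,4S)‑4‑{(1R,3aR,7aS)‑3‑oxo‑1‑[(1S)‑1‑(triethylsilyloxy)butyl]‑1,3,3a,6,7,7a‑hexahydro‑2‑benzofuran‑1‑yl}hept‑2‑enedioate | COC(=O)CC[C@@H](/C=C/C(=O)OC(C)(C)C)[C@@]1([C@@H](O[Si](CC)(CC)CC)CCC)OC(=O)[C@@H]2C=CCC[C@H]12 | intermediate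
15 | Michael adduct: 2‑oxabicyclo[2.2.1]heptan‑3‑one with ring B fused, exo‑CH2CH2CO2Me on C6, endo‑CH2CO2t‑Bu on C7, (S)‑1‑(triethylsilyloxy)butyl on C3' (6S,7S,3'R,3a'S,7a'S,8'S) | COC(=O)CC[C@H]1[C@H](CC(=O)OC(C)(C)C)[C@@]23C=CCC[C@@H]2[C@]1([C@@H](O[Si](CC)(CC)CC)CCC)OC3=O | intermediate (not isolated)
16 | ring‑A β‑keto ester, enol form (C3a–OH, C7a–CO2t‑Bu, 8'‑OSiEt3) | CC(C)(C)OC(=O)C2=C(O)CC[C@H]1[C@H]2[C@@]23C=CCC[C@@H]2[C@]1([C@@H](O[Si](CC)(CC)CC)CCC)OC3=O | intermediate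
17 | enol triflate of 16 | CC(C)(C)OC(=O)C2=C(OS(=O)(=O)C(F)(F)F)CC[C@H]1[C@H]2[C@@]23C=CCC[C@@H]2[C@]1([C@@H](O[Si](CC)(CC)CC)CCC)OC3=O | intermediate
18 | hydroxy acid triflate (C7a–CO2H, C3a–OTf, (8'S)‑OH) | OC(=O)C2=C(OS(=O)(=O)C(F)(F)F)CC[C@H]1[C@H]2[C@@]23C=CCC[C@@H]2[C@]1([C@@H](O)CCC)OC3=O | intermediate
19 | keto acid triflate (butanoyl on C3') | OC(=O)C2=C(OS(=O)(=O)C(F)(F)F)CC[C@H]1[C@H]2[C@@]23C=CCC[C@@H]2[C@]1(C(=O)CCC)OC3=O | intermediate
20 | pent‑1‑yne | CCCC#C | starting material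
21 | enyne keto acid (C3a–C≡C–Pr, C7a–CO2H) | OC(=O)C2=C(C#CCCC)CC[C@H]1[C@H]2[C@@]23C=CCC[C@@H]2[C@]1(C(=O)CCC)OC3=O | intermediate (not isolated)
22 | target, (3Z,6S,7S,3'R,3a'S,7a'S) | CCC/C=C1\OC(=O)C2=C1CC[C@H]1[C@H]2[C@@]23C=CCC[C@@H]2[C@]1(C(=O)CCC)OC3=O | target

## Count and risks

Total steps: 15. Longest linear sequence: 13 (steps 1–4 and 7–15; steps 5–6 make boronate 9).

The three steps most likely to fail:

Step 4 (an electron‑poor diene with an enone: rate, and regio‑ and facial selectivity at 80 °C). The fallback sets out from 4 and returns at 6. Compound 4 is combined instead with the electron‑rich diene methyl (2E)‑4‑[(tert‑butyldimethylsilyl)oxy]penta‑2,4‑dienoate F1 (one step from commercial methyl (2E)‑4‑oxopent‑2‑enoate, TBSOTf, Et3N), which should react at or below room temperature with the same hydrogen‑bond‑controlled facial sense. This gives the silyl enol ether methyl (1R,6S)‑3‑[(tert‑butyldimethylsilyl)oxy]‑6‑[(2S)‑2‑hydroxypentanoyl]cyclohex‑2‑ene‑1‑carboxylate F2. CsF/PhNTf2 converts it regiospecifically into the enol triflate methyl (1R,6S)‑6‑[(2S)‑2‑hydroxypentanoyl]‑3‑{[(trifluoromethyl)sulfonyl]oxy}cyclohex‑2‑ene‑1‑carboxylate F3, and formate reduction (Pd(OAc)2, PPh3, HCO2H, Bu3N) of the triflate gives 6.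

Step 7 (a hindered ketone and a functionalised (Z)‑boronate, with two stereocentres made at once). The fallback sets out from 6 and returns at 10 and replaces the allylboration by a Hosomi–Sakurai addition. The allylsilane methyl (4E)‑6‑(trimethylsilyl)hex‑4‑enoate F4 (cross‑metathesis of allyltrimethylsilane with methyl pent‑4‑enoate) is added to the TiCl4 chelate of 6 (CH2Cl2, −78 °C). The open antiperiplanar transition state on the chelated α‑hydroxy ketone should give the same C3' face and the same syn C3'–O/C6 relationship, leading to 10.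

Step 11 (trans selectivity of the Michael closure, then Dieckmann closure of the strained trans‑fused ring A). The fallback sets out from 14 and returns at 16. The reaction is stopped after the Michael addition (1.05 equiv KN(SiMe3)2, −78 °C, AcOH quench) and diester 15 is isolated. Its methyl ester is cleaved selectively with Me3SnOH (1,2‑dichloroethane, 80 °C) to the carboxylic acid F5 (15 with CO2H in place of CO2Me). The acid is activated with carbonyldiimidazole as the acyl imidazolide F6, and ring A is closed by irreversible intramolecular C‑acylation of the tert‑butyl ester enolate (LiN(SiMe3)2, THF, −78 °C → rt) to give 16.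

## Further compounds

F1 | step 4 | methyl (2E)‑4‑[(tert‑butyldimethylsilyl)oxy]penta‑2,4‑dienoate | C=C(O[Si](C)(C)C(C)(C)C)/C=C/C(=O)OC
F2 | step 4 | methyl (1R,6S)‑3‑[(tert‑butyldimethylsilyl)oxy]‑6‑[(2S)‑2‑hydroxypentanoyl]cyclohex‑2‑ene‑1‑carboxylate | CCC[C@H](O)C(=O)[C@H]1CCC(O[Si](C)(C)C(C)(C)C)=C[C@H]1C(=O)OC
F3 | step 4 | methyl (1R,6S)‑6‑[(2S)‑2‑hydroxypentanoyl]‑3‑{[(trifluoromethyl)sulfonyl]oxy}cyclohex‑2‑ene‑1‑carboxylate | CCC[C@H](O)C(=O)[C@H]1CCC(OS(=O)(=O)C(F)(F)F)=C[C@H]1C(=O)OC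
F4 | step 7 | methyl (4E)‑6‑(trimethylsilyl)hex‑4‑enoate | COC(=O)CC/C=C/C[Si](C)(C)C
F5 | step 11 | carboxylic acid from 15 (CO2H in place of CO2Me) | OC(=O)CC[C@H]1[C@H](CC(=O)OC(C)(C)C)[C@@]23C=CCC[C@@H]2[C@]1([C@@H](O[Si](CC)(CC)CC)CCC)OC3=O
F6 | step 11 | N‑acylimidazole of F5 | O=C(CC[C@H]1[C@H](CC(=O)OC(C)(C)C)[C@@]23C=CCC[C@@H]2[C@]1([C@@H](O[Si](CC)(CC)CC)CCC)OC3=O)n1ccnc1
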